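**Plan** (labdane numbering: decalin C1–C10, side chain C11–C16, C17 on C8, C20 on C10)

1. Retrosynthesis: remove the C2 acetate, cut C11–C12 (Wittig, then hydrogenation), then cut C8–C9 and C5–C10 together, which opens ring B and ring A in one stroke to an acyclic tetraene-al.
2. Enabling feature: ring B is a cyclohexene in which C8–C9 and C5–C10 are the two σ bonds of a [4+2] between a C5=C6–C7=C8 diene and a C9=C10 enal, and the four ring-A carbons C1–C4 are the tether. A silyl group on C8 makes the adduct an allylsilane, so that SE2' protodesilylation moves the new alkene from C6=C7 to C7=C8.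
3. Forward: geranyl acetate gives C11, the E C9=C10 alkene and C1–C3; O2 comes from enamine α-oxygenation, C3–C4 from a Mukaiyama aldol, the diene from HWE and hydroalumination–methylation; then the cycloaddition, Wittig, protodesilylation/deprotection, hydrogenation and acetylation.
4. Stereochemistry: C2 from the amine catalyst, C3 by Felkin–Anh addition, C5/C9/C10 in the cycloaddition (E-enal, endo formyl, chair tether steered by the C2/C3 dioxolane), C13 from desymmetrization of 3-methylglutaric anhydride.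

Key step: step 12

Assumption: in step 1 the dihydroquinidine-derived catalyst (DHQD)2AQN is taken to give the (S)-hemiester; if the sense is opposite, its pseudo-enantiomer (DHQ)2AQN is used.

**Step 1**
Reactants: 1 3-methylglutaric anhydride
Product: 2 (3S)-5-methoxy-3-methyl-5-oxopentanoic acid
Conditions: MeOH (10 equiv), (DHQD)2AQN (10 mol%), Et2O, −40 °C
Reagents that add atoms: methanol, CO
Why: Alcoholytic desymmetrization of a prochiral cyclic anhydride under cinchona-alkaloid general-base catalysis differentiates the two enantiotopic carbonyl groups and sets the future C13 centre.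

**Step 2**
Reactants: 2 (3S)-5-methoxy-3-methyl-5-oxopentanoic acid
Product: 3 methyl (3R)-4-iodo-3-methylbutanoate
Conditions: PhI(OAc)2, I2, cyclohexane, hν, reflux
Reagents that add atoms: iodine, II
Why: Hunsdiecker-type photolytic iododecarboxylation through the acyl hypoiodite gives the primary iodide, and the stereocentre next to the radical carbon is not touched (the descriptor changes only by priority).

**Step 3**
Reactants: 3 methyl (3R)-4-iodo-3-methylbutanoate
Product: 4 [(2R)-4-methoxy-2-methyl-4-oxobutyl]triphenylphosphonium iodide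
Conditions: PPh3, MeCN, reflux
Reagents that add atoms: triphenylphosphine, c1ccc(cc1)P(c1ccccc1)c1ccccc1
Why: SN2 quaternisation of a primary iodide by the phosphine gives the Wittig salt.

**Step 4**
Reactants: 5 geranyl acetate
Product: 6 (2E)-3-methyl-6-oxohex-2-en-1-yl acetate
Conditions: O3 (1 equiv), CH2Cl2–pyridine, −78 °C; then Me2S
Reagents that add atoms: ozone, [O-][O+]=O
Why: Ozonolysis should attack the electron-rich 6,7-alkene in preference to the 2,3-alkene deactivated by the allylic acetate, which keeps the E-trisubstituted alkene that becomes the dienophile.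

**Step 5**
Reactants: 6 (2E)-3-methyl-6-oxohex-2-en-1-yl acetate
Product: 7 (2R,4E)-6-acetoxy-4-methyl-1-oxohex-4-en-2-yl benzoate
Conditions: (PhCO2)2, (R)-α,α-diphenylprolinol trimethylsilyl ether (10 mol%), THF, 0 °C
Reagents that add atoms: dibenzoyl peroxide, O=C(OOC(=O)c1ccccc1)c1ccccc1
Why: Enamine-catalysed α-benzoyloxylation, in which the diphenyl(silyloxy)methyl group shields one face of the E-enamine so that the peroxide oxygen is delivered to the open face and C2 is set as R.

**Step 6**
Reactants: 7 (2R,4E)-6-acetoxy-4-methyl-1-oxohex-4-en-2-yl benzoate; 8 2-methyl-1-(trimethylsilyloxy)prop-1-ene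
Product: 9 (2E,5R,6S)-1-acetoxy-6-hydroxy-3,7,7-trimethyl-8-oxooct-2-en-5-yl benzoate
Conditions: BF3·OEt2 (1.1 equiv), CH2Cl2, −78 °C; then aq. NaHCO3
Reagents that add atoms: none
Why: Mukaiyama aldol addition under non-chelating activation, where Felkin–Anh attack of the tetrasubstituted enol silane anti to the C2–O bond gives the 2,3-anti (erythro) relationship (C3 as S) and creates the C4 gem-dimethyl quaternary carbon.

**Step 7**
Reactants: 9 (2E,5R,6S)-1-acetoxy-6-hydroxy-3,7,7-trimethyl-8-oxooct-2-en-5-yl benzoate; 10 diethyl [3-(trimethylsilyl)prop-2-yn-1-yl]phosphonate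
Product: 11 (2E,5R,6S,8E)-1-acetoxy-6-hydroxy-3,7,7-trimethyl-11-(trimethylsilyl)undeca-2,8-dien-10-yn-5-yl benzoate
Conditions: LiN(SiMe3)2 (2.2 equiv), THF, −78 to 0 °C
Reagents that add atoms: none
Why: Horner–Wadsworth–Emmons olefination of the non-enolisable neopentyl aldehyde gives the E-enyne, the second equivalent of base holding the C3 hydroxyl as its lithium alkoxide at low temperature; a benzoyl shift between O2 and O3 would be of no consequence because both esters are removed next.

**Step 8**
Reactants: 11 (2E,5R,6S,8E)-1-acetoxy-6-hydroxy-3,7,7-trimethyl-11-(trimethylsilyl)undeca-2,8-dien-10-yn-5-yl benzoate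
Product: 12 (2E,5R,6S,8E)-3,7,7-trimethyl-11-(trimethylsilyl)undeca-2,8-dien-10-yne-1,5,6-triol
Conditions: i-Bu2AlH (6 equiv), CH2Cl2, −78 to −20 °C; then aq. potassium sodium tartrate
Reagents that add atoms: none
Why: Hydride cleavage of the benzoate and acetate at low temperature, where the silylalkyne is not hydroaluminated; basic methanolysis is avoided because it would cleave the C(sp)–Si bond.

**Step 9**
Reactants: 12 (2E,5R,6S,8E)-3,7,7-trimethyl-11-(trimethylsilyl)undeca-2,8-dien-10-yne-1,5,6-triol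
Product: 13 (2E)-4-{(4R,5S)-2,2-dimethyl-5-[(3E)-2-methyl-6-(trimethylsilyl)hex-3-en-5-yn-2-yl]-1,3-dioxolan-4-yl}-3-methylbut-2-en-1-ol
Conditions: Me2C(OMe)2, pyridinium p-toluenesulfonate (cat.), CH2Cl2, rt; then MeOH, rt (brief)
Reagents that add atoms: 2,2-dimethoxypropane, COC(C)(C)OC
Why: Acid-catalysed transketalisation closes the cis-4,5-disubstituted dioxolane on the only vicinal diol, a temporary ring that protects O2/O3 and pre-organises the tether.

**Step 10**
Reactants: 13 (2E)-4-{(4R,5S)-2,2-dimethyl-5-[(3E)-2-methyl-6-(trimethylsilyl)hex-3-en-5-yn-2-yl]-1,3-dioxolan-4-yl}-3-methylbut-2-en-1-ol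
Product: 15 (2E)-4-{(4R,5S)-2,2-dimethyl-5-[(3E,5E)-2-methyl-6-(trimethylsilyl)hepta-3,5-dien-2-yl]-1,3-dioxolan-4-yl}-3-methylbut-2-en-1-ol, via alkenylalane 14 (not isolated)
Conditions: i-Bu2AlH (2.5 equiv), heptane, rt to 50 °C; MeLi (2.5 equiv), Et2O, 0 °C; MeI (excess), rt
Reagents that add atoms: iodomethane, CI
Why: Hydroalumination of a 1-silylalkyne places aluminium on the silicon-bearing carbon and, in a hydrocarbon without donor, gives the net trans adduct, whose lithium ate complex is methylated with retention, so that the new methyl is cis and the silyl group trans to C6.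

**Step 11**
Reactants: 15 (2E)-4-{(4R,5S)-2,2-dimethyl-5-[(3E,5E)-2-methyl-6-(trimethylsilyl)hepta-3,5-dien-2-yl]-1,3-dioxolan-4-yl}-3-methylbut-2-en-1-ol
Product: 16 (2E)-4-{(4R,5S)-2,2-dimethyl-5-[(3E,5E)-2-methyl-6-(trimethylsilyl)hepta-3,5-dien-2-yl]-1,3-dioxolan-4-yl}-3-methylbut-2-enal
Conditions: MnO2 (activated, excess), CH2Cl2, rt
Reagents that add atoms: none
Why: Chemoselective oxidation of the primary allylic alcohol gives the E-enal without touching the dienylsilane or the acetonide.

**Step 12**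
Reactants: 16 (2E)-4-{(4R,5S)-2,2-dimethyl-5-[(3E,5E)-2-methyl-6-(trimethylsilyl)hepta-3,5-dien-2-yl]-1,3-dioxolan-4-yl}-3-methylbut-2-enal
Product: 17 2α,3α-isopropylidenedioxy-8β-trimethylsilyl-drim-6-en-11-al (8α-methyl; 5α-H; 9α-H; 10β-methyl)
Conditions: Me2AlCl (1.5 equiv), CH2Cl2, −78 to −20 °C; then aq. NaHCO3
Reagents that add atoms: none
Why: The aluminium-complexed E-enal (C9=C10) adds suprafacially to the s-cis C5=C6–C7=C8 diene in a concerted, asynchronous intramolecular Diels–Alder reaction in which the C5–C10 bond runs ahead of the C8–C9 bond. The closest known reaction type is the type 1 intramolecular Diels–Alder reaction of 1,7,9-decatrienals with a terminally activated dienophile, combined with the use of 1-silyl dienes that give allylsilane adducts. Ring B is closed as the six-membered cycloadduct ring by the C8–C9 and C5–C10 bonds, and ring A is closed at the same moment by the C5–C10 bond through the four-atom tether C1–C4 (six-membered, fused). C9 and C10 follow from the E geometry of the enal (formyl and methyl cis), the trans fusion at C5/C10 from the endo position of the complexed formyl group with the tether exo, C8 (silyl β, pseudoaxial) from the diene geometry, and the absolute sense from C2 and C3, because only one trans transition state has a chair tether with O2 equatorial while the other would place O2 syn-axial to the C10 and C4 methyl groups. The step needs endo and π-facial selectivity, which the Lewis acid and the cis-fused dioxolane on the tether should secure, and its regiochemistry is fixed by the tether.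

**Step 13**
Reactants: 17 2α,3α-isopropylidenedioxy-8β-trimethylsilyl-drim-6-en-11-al; 4 [(2R)-4-methoxy-2-methyl-4-oxobutyl]triphenylphosphonium iodide
Product: 19 methyl (11Z,13R)-2α,3α-isopropylidenedioxy-8β-trimethylsilyl-labda-6,11-dien-15-oate, via ylide 18 (not isolated)
Conditions: NaN(SiMe3)2, THF, −78 °C; then 17, −78 °C to rt
Reagents that add atoms: none
Why: Wittig olefination with the non-stabilised ylide forms C11=C12 (Z expected, of no consequence because it is hydrogenated) and brings in C12–C16 with the C13 centre; it is run before desilylation so that no epimerisable β,γ-unsaturated aldehyde is ever present.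

**Step 14**
Reactants: 19 methyl (11Z,13R)-2α,3α-isopropylidenedioxy-8β-trimethylsilyl-labda-6,11-dien-15-oate
Product: 21 methyl (11Z,13R)-2α,3α-dihydroxylabda-7,11-dien-15-oate, via Δ7-acetonide 20 (not isolated)
Conditions: CF3CO2H, CH2Cl2, 0 °C; then THF–H2O, rt
Reagents that add atoms: none
Why: SE2' protodesilylation of the allylsilane, in which the proton adds at C6 anti to the pseudoaxial C8–Si bond and loss of silicon places the double bond at C7=C8 regiospecifically, after which aqueous acid hydrolyses the acetonide.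

**Step 15**
Reactants: 21 methyl (11Z,13R)-2α,3α-dihydroxylabda-7,11-dien-15-oate
Product: 22 methyl (13S)-2α,3α-dihydroxylabd-7-en-15-oate
Conditions: H2 (1 atm), RhCl(PPh3)3 (5 mol%), benzene–EtOH, rt
Reagents that add atoms: none
Why: Homogeneous hydrogenation with RhCl(PPh3)3 should saturate the disubstituted C11=C12 alkene and leave the trisubstituted C7=C8 alkene.

**Step 16**
Reactants: 22 methyl (13S)-2α,3α-dihydroxylabd-7-en-15-oate
Product: 23 methyl (13S)-2α-acetoxy-3α-hydroxylabd-7-en-15-oate (CNP0571009.1)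
Conditions: Ac2O (1.1 equiv), pyridine, CH2Cl2, 0 °C
Reagents that add atoms: acetic anhydride, CC(=O)OC(C)=O
Why: The equatorial 2α-hydroxyl should be acylated in preference to the axial 3α-hydroxyl, which is neopentylic and flanked by the C4 gem-dimethyl group.

**Compound list**

1 | 3-methylglutaric anhydride | CC1CC(=O)OC(=O)C1 | starting material
2 | (3S)-5-methoxy-3-methyl-5-oxopentanoic acid | COC(=O)C[C@@H](C)CC(=O)O | intermediate
3 | methyl (3R)-4-iodo-3-methylbutanoate | COC(=O)C[C@@H](C)CI | intermediate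
4 | [(2R)-4-methoxy-2-methyl-4-oxobutyl]triphenylphosphonium iodide | COC(=O)C[C@@H](C)C[P+](c1ccccc1)(c1ccccc1)c1ccccc1.[I-] | intermediate
5 | geranyl acetate | CC(C)=CCC/C(C)=C/COC(C)=O | starting material
6 | (2E)-3-methyl-6-oxohex-2-en-1-yl acetate | O=CCC/C(C)=C/COC(C)=O | intermediate
7 | (2R,4E)-6-acetoxy-4-methyl-1-oxohex-4-en-2-yl benzoate | O=C[C@H](OC(=O)c1ccccc1)C/C(C)=C/COC(C)=O | intermediate
8 | 2-methyl-1-(trimethylsilyloxy)prop-1-ene | CC(C)=CO[Si](C)(C)C | starting material
9 | (2E,5R,6S)-1-acetoxy-6-hydroxy-3,7,7-trimethyl-8-oxooct-2-en-5-yl benzoate | O=CC(C)(C)[C@H](O)[C@H](OC(=O)c1ccccc1)C/C(C)=C/COC(C)=O | intermediate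
10 | diethyl [3-(trimethylsilyl)prop-2-yn-1-yl]phosphonate | CCOP(=O)(CC#C[Si](C)(C)C)OCC | starting material
11 | (2E,5R,6S,8E)-1-acetoxy-6-hydroxy-3,7,7-trimethyl-11-(trimethylsilyl)undeca-2,8-dien-10-yn-5-yl benzoate | C[Si](C)(C)C#C/C=C/C(C)(C)[C@H](O)[C@H](OC(=O)c1ccccc1)C/C(C)=C/COC(C)=O | intermediate
12 | (2E,5R,6S,8E)-3,7,7-trimethyl-11-(trimethylsilyl)undeca-2,8-dien-10-yne-1,5,6-triol | C[Si](C)(C)C#C/C=C/C(C)(C)[C@H](O)[C@H](O)C/C(C)=C/CO | intermediate
13 | (2E)-4-{(4R,5S)-2,2-dimethyl-5-[(3E)-2-methyl-6-(trimethylsilyl)hex-3-en-5-yn-2-yl]-1,3-dioxolan-4-yl}-3-methylbut-2-en-1-ol | C[Si](C)(C)C#C/C=C/C(C)(C)[C@@H]1OC(C)(C)O[C@@H]1C/C(C)=C/CO | intermediate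
14 | alkenylalane: diisobutylaluminium alkoxide of 13 carrying a diisobutylalanyl group on the silyl-bearing carbon, aluminium cis to C6 | C[Si](C)(C)/C(=C/C=C/C(C)(C)[C@@H]1OC(C)(C)O[C@@H]1C/C(C)=C/CO[Al](CC(C)C)CC(C)C)[Al](CC(C)C)CC(C)C | intermediate
15 | (2E)-4-{(4R,5S)-2,2-dimethyl-5-[(3E,5E)-2-methyl-6-(trimethylsilyl)hepta-3,5-dien-2-yl]-1,3-dioxolan-4-yl}-3-methylbut-2-en-1-ol | C[Si](C)(C)/C(C)=C/C=C/C(C)(C)[C@@H]1OC(C)(C)O[C@@H]1C/C(C)=C/CO | intermediate
16 | (2E)-4-{(4R,5S)-2,2-dimethyl-5-[(3E,5E)-2-methyl-6-(trimethylsilyl)hepta-3,5-dien-2-yl]-1,3-dioxolan-4-yl}-3-methylbut-2-enal | C[Si](C)(C)/C(C)=C/C=C/C(C)(C)[C@@H]1OC(C)(C)O[C@@H]1C/C(C)=C/C=O | intermediate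
17 | 2α,3α-isopropylidenedioxy-8β-trimethylsilyl-drim-6-en-11-al | O=C[C@H]1[C@@](C)([Si](C)(C)C)C=C[C@H]2C(C)(C)[C@@H]3OC(C)(C)O[C@@H]3C[C@]12C | intermediate
18 | [(2R)-4-methoxy-2-methyl-4-oxobutylidene]triphenylphosphorane | COC(=O)C[C@@H](C)C=P(c1ccccc1)(c1ccccc1)c1ccccc1 | intermediate
19 | methyl (11Z,13R)-2α,3α-isopropylidenedioxy-8β-trimethylsilyl-labda-6,11-dien-15-oate | COC(=O)C[C@@H](C)/C=C\[C@H]1[C@@](C)([Si](C)(C)C)C=C[C@H]2C(C)(C)[C@@H]3OC(C)(C)O[C@@H]3C[C@]12C | intermediate
20 | methyl (11Z,13R)-2α,3α-isopropylidenedioxylabda-7,11-dien-15-oate | COC(=O)C[C@@H](C)/C=C\[C@H]1C(C)=CC[C@H]2C(C)(C)[C@@H]3OC(C)(C)O[C@@H]3C[C@]12C | intermediate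
21 | methyl (11Z,13R)-2α,3α-dihydroxylabda-7,11-dien-15-oate | COC(=O)C[C@@H](C)/C=C\[C@H]1C(C)=CC[C@H]2C(C)(C)[C@H](O)[C@H](O)C[C@]12C | intermediate
22 | methyl (13S)-2α,3α-dihydroxylabd-7-en-15-oate | COC(=O)C[C@@H](C)CC[C@H]1C(C)=CC[C@H]2C(C)(C)[C@H](O)[C@H](O)C[C@]12C | intermediate
23 | methyl (13S)-2α-acetoxy-3α-hydroxylabd-7-en-15-oate (CNP0571009.1) | COC(=O)C[C@@H](C)CC[C@H]1C(C)=CC[C@H]2C(C)(C)[C@H](O)[C@H](OC(C)=O)C[C@]12C | target

**Count and risks**

Total step count: 16. Longest linear sequence: 13 (steps 4 to 16; steps 1 to 3 make the side-chain salt 4).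

Most likely to fail, riskiest first:

Step 12. The diene terminus C8 is fully substituted and the enal is β,β-disubstituted, so the cycloaddition may be slow; opening of the dioxolane by the Lewis acid or oligomerisation could then compete, and the endo preference could erode towards cis-fused material. The fallback sets out from 16 and makes the dienophile cationic. Acetalisation with 1,2-bis(trimethylsilyloxy)ethane and catalytic Me3SiOTf at −78 °C gives the 1,3-dioxolane acetal F1. More Me3SiOTf opens the acetal to an alkoxy-allyl cation, which should undergo a stepwise cationic [4+2] with the dienylsilane at low temperature to give the cycloadduct acetal F2. Transacetalisation with pyridinium p-toluenesulfonate in wet acetone, which keeps the acetonide, returns to the route at 17.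

Step 10. The oxygen functions of 13 may act as internal donors and stop the cis-to-trans isomerisation of the alkenylalane, giving a mixture of double-bond isomers, and the alane may reductively open the acetonide. The fallback sets out from 9 and fixes the vinylsilane geometry on a small fragment. 3-(Trimethylsilyl)prop-2-yn-1-ol with NaAlH2(OCH2CH2OMe)2 and then I2 gives (2Z)-3-iodo-3-(trimethylsilyl)prop-2-en-1-ol F3 (aluminium and then iodine held cis to the hydroxymethyl group by the alkoxide). Me2CuLi gives (2E)-3-(trimethylsilyl)but-2-en-1-ol F4, CBr4/PPh3 the bromide F5, and Arbuzov reaction with P(OEt)3 the allylic phosphonate F6. Horner–Wadsworth–Emmons reaction of 9 with F6 and LiN(SiMe3)2 gives the dienylsilane diester F7, K2CO3 in MeOH the triol F8, and the conditions of step 9 return to the route at 15.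

Step 13. The formyl group on C9 lies between two quaternary carbons, so addition of the branched ylide may be slow and enolisation with epimerisation at C9 may compete. The fallback sets out from 17 and forms C11–C12 by sp3–sp2 coupling instead. Methylenation with Ph3P=CH2 gives the vinyl compound F9. Methyl but-2-ynoate with NaI in AcOH gives methyl (2Z)-3-iodobut-2-enoate F10. Hydroboration of the terminal alkene of F9 with 9-BBN and Suzuki–Miyaura coupling with F10 (PdCl2(dppf), Cs2CO3) gives the Z-enoate F11. Copper hydride conjugate reduction (Cu(OAc)2, DTBM-SEGPHOS in the enantiomer that gives 13S, polymethylhydrosiloxane, t-BuOH) sets C13 and gives the saturated ester F12. The conditions of step 14 then return to the route at 22, and step 15 is not needed.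

**Further compounds**

F1 | step 12 | 2-[(1E)-2-methyl-3-{(4R,5S)-2,2-dimethyl-5-[(3E,5E)-2-methyl-6-(trimethylsilyl)hepta-3,5-dien-2-yl]-1,3-dioxolan-4-yl}prop-1-en-1-yl]-1,3-dioxolane | C[Si](C)(C)/C(C)=C/C=C/C(C)(C)[C@@H]1OC(C)(C)O[C@@H]1C/C(C)=C/C2OCCO2
F2 | step 12 | 1,3-dioxolane acetal of 17 | O1CCOC1[C@H]2[C@@](C)([Si](C)(C)C)C=C[C@H]3C(C)(C)[C@@H]4OC(C)(C)O[C@@H]4C[C@]23C
F3 | step 10 | (2Z)-3-iodo-3-(trimethylsilyl)prop-2-en-1-ol | OC/C=C(\I)[Si](C)(C)C
F4 | step 10 | (2E)-3-(trimethylsilyl)but-2-en-1-ol | OC/C=C(\C)[Si](C)(C)C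
F5 | step 10 | [(2E)-4-bromobut-2-en-2-yl]trimethylsilane | BrC/C=C(\C)[Si](C)(C)C
F6 | step 10 | diethyl [(2E)-3-(trimethylsilyl)but-2-en-1-yl]phosphonate | CCOP(=O)(C/C=C(\C)[Si](C)(C)C)OCC
F7 | step 10 | (2E,5R,6S,8E,10E)-1-acetoxy-6-hydroxy-3,7,7-trimethyl-11-(trimethylsilyl)dodeca-2,8,10-trien-5-yl benzoate | C[Si](C)(C)/C(C)=C/C=C/C(C)(C)[C@H](O)[C@H](OC(=O)c1ccccc1)C/C(C)=C/COC(C)=O
F8 | step 10 | (2E,5R,6S,8E,10E)-3,7,7-trimethyl-11-(trimethylsilyl)dodeca-2,8,10-triene-1,5,6-triol | C[Si](C)(C)/C(C)=C/C=C/C(C)(C)[C@H](O)[C@H](O)C/C(C)=C/CO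
F9 | step 13 | 9β-vinyl analogue of 17 (formyl replaced by ethenyl) | C=C[C@H]1[C@@](C)([Si](C)(C)C)C=C[C@H]2C(C)(C)[C@@H]3OC(C)(C)O[C@@H]3C[C@]12C
F10 | step 13 | methyl (2Z)-3-iodobut-2-enoate | COC(=O)/C=C(/C)I
F11 | step 13 | methyl (13Z)-2α,3α-isopropylidenedioxy-8β-trimethylsilyl-labda-6,13-dien-15-oate | COC(=O)/C=C(/C)CC[C@H]1[C@@](C)([Si](C)(C)C)C=C[C@H]2C(C)(C)[C@@H]3OC(C)(C)O[C@@H]3C[C@]12C
F12 | step 13 | methyl (13S)-2α,3α-isopropylidenedioxy-8β-trimethylsilyl-labd-6-en-15-oate | COC(=O)C[C@@H](C)CC[C@H]1[C@@](C)([Si](C)(C)C)C=C[C@H]2C(C)(C)[C@@H]3OC(C)(C)O[C@@H]3C[C@]12C
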